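**Retrosynthetic overview** (quinone numbering: C1(=O), C2 henicosyl, C3 methyl, C4(=O), C5–H, C6 OMe)

1. Target 16 ⇐ oxidative dealkylation of trialkoxyarene 15 ⇐ O-methylation (the C6 oxygen) of phenol 14.
2. 14 ⇐ Danheiser benzannulation: the two-carbon unit C4–C5 (ethoxyethyne 9) is inserted between C3 and C6 of the four-carbon unit C6–C1–C2–C3 (cyclobutenone 8), forming the C5–C6 and C3–C4 bonds in one operation.
3. Enabling feature: in the quinone ring the oxygens on C4 and C6 are meta across the unsubstituted C5–H, the signature of a ketene carbonyl (C6) joined to an ynol ether (C4–C5). C1 is carried at the hydroquinone level as the methoxy-bearing sp3 carbon of 8.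
4. 8 ⇐ 1,2-addition of henicosylmagnesium bromide to vinylogous ester 4 with 1,3-carbonyl transposition ⇐ [2+2] cycloaddition of methoxyketene (from 1) with 1-ethoxyprop-1-yne 2.
5. Ring order: the cyclobutene ring first (step 1), then the only six-membered ring (step 3), in which the four-membered ring is consumed.

Key step: step 3

Remark on the chemistry: 2 and 5 are taken as catalogue compounds; 4, 7, 8, 11 and 13 are racemic or diastereomeric mixtures, which is without consequence because every stereocentre is erased in step 3 and the target is achiral.

**Step 1**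
Reactants: 1 methoxyacetyl chloride; 2 1-ethoxyprop-1-yne
Product: 4 3-ethoxy-4-methoxy-2-methylcyclobut-2-en-1-one, via methoxyketene 3 (not isolated)
Conditions: Et3N, Et2O, 0 °C → rt, slow addition of 1
Reagents that add atoms: none
Why: Et3N dehydrochlorinates 1 to methoxyketene 3, which the electron-rich alkyne 2 should trap in a thermal ketene–ynol ether [2+2] cycloaddition with polarity-matched regiochemistry (ketene carbonyl carbon to the methyl-bearing alkyne carbon), giving vinylogous ester 4 as a racemate.

**Step 2**
Reactants: 4 3-ethoxy-4-methoxy-2-methylcyclobut-2-en-1-one; 5 1-bromohenicosane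
Product: 8 3-henicosyl-4-methoxy-2-methylcyclobut-2-en-1-one, via henicosylmagnesium bromide 6 (not isolated), via cyclobutenol adduct 7 (not isolated)
Conditions: 5, Mg, THF, 45 °C; add 4, −40 → −20 °C; then cold 1 M HCl, 0 °C → rt
Reagents that add atoms: water, O
Why: Stork–Danheiser-type 1,3-carbonyl transposition, in which Grignard reagent 6 adds 1,2 to the vinylogous ester carbonyl of 4 (enolization is blocked because the enolate would be a cyclobutadiene) and cold aqueous acid hydrolyses the enol ether of carbinol 7 with loss of water to the transposed enone 8, the covalent magnesium alkoxide being expected to resist anion-accelerated ring opening at low temperature.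

**Step 3**
Reactants: 8 3-henicosyl-4-methoxy-2-methylcyclobut-2-en-1-one; 9 ethoxyethyne
Product: 14 5-ethoxy-3-henicosyl-2-methoxy-4-methylphenol, via vinylketene 10 (not isolated), via vinylcyclobutenone 11 (not isolated), via dienylketene 12 (not isolated), via cyclohexadienone 13 (not isolated)
Conditions: 9 (3 equiv), PhMe, sealed tube, 80 °C, then 110 °C
Reagents that add atoms: none
Why: Danheiser benzannulation, a pericyclic cascade in which thermal 4π electrocyclic opening of 8 breaks the acyl–CH(OMe) bond to give vinylketene 10, whose ketene C=C undergoes [2+2] cycloaddition with 9 to give 4-vinylcyclobutenone 11, which opens (4π) to dienylketene 12, closes by 6π electrocyclization to dienone 13 and tautomerizes to phenol 14. The closest known reaction type is the cyclobutenone/alkoxyacetylene benzannulation that gives 3-alkoxyphenols; the 4-methoxy group is the only variation and, as a donor on the breaking bond, should lower the temperature of the first ring opening to one that ethoxyethyne tolerates. The transient four-membered ring of 11 is closed by the ketene–alkyne [2+2] cycloaddition and the six-membered ring by thermal disrotatory 6π electrocyclization of 12 (bond between the ketene carbon and the methoxy-bearing terminus), with aromatization as the driving force. No stereocentre is created and the one in 8 is erased. The step needs regiocontrol in the [2+2] event, secured by matched polarization (the nucleophilic CH terminus of the ynol ether bonds to the electrophilic ketene carbonyl carbon, C5 to C6, and the ethoxy-bearing carbon to the methyl-bearing ketene terminus, C4 to C3), and an E vinylketene, secured by outward rotation of the donor methoxy group. Net, the two alkyne carbons are inserted into the acyl–vinyl bond of 8, so all five substituents of the arene are placed in one operation with no atom lost.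

**Step 4**
Reactants: 14 5-ethoxy-3-henicosyl-2-methoxy-4-methylphenol
Product: 15 1-ethoxy-3-henicosyl-4,5-dimethoxy-2-methylbenzene
Conditions: MeI, K2CO3, acetone, reflux
Reagents that add atoms: iodomethane, CI
Why: Williamson ether synthesis at the only acidic site of 14, a phenol flanked by one methoxy group and one ring hydrogen, so O-methylation should be clean.

**Step 5**
Reactants: 15 1-ethoxy-3-henicosyl-4,5-dimethoxy-2-methylbenzene
Product: 16 2-henicosyl-6-methoxy-3-methylcyclohexa-2,5-diene-1,4-dione
Conditions: (NH4)2Ce(NO3)6, MeCN/CH2Cl2/H2O, 0 °C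
Reagents that add atoms: water, O
Why: oxidative dealkylation of a 1,4-dialkoxyarene by tetravalent cerium, in which two one-electron oxidations and addition of water at the para-related ethoxy- and methoxy-bearing carbons release ethanol and methanol and give the para-quinone, the third alkoxy group surviving as the vinylogous ester methoxy group as in other 1,2,4-trialkoxybenzenes.

**Compound list**

1 | methoxyacetyl chloride | COCC(Cl)=O | starting material
2 | 1-ethoxyprop-1-yne | CC#COCC | starting material
3 | methoxyketene (2-methoxyethen-1-one) | COC=C=O | intermediate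
4 | 3-ethoxy-4-methoxy-2-methylcyclobut-2-en-1-one (racemic) | CCOC1=C(C)C(=O)C1OC | intermediate
5 | 1-bromohenicosane | CCCCCCCCCCCCCCCCCCCCCBr | starting material
6 | henicosylmagnesium bromide | CCCCCCCCCCCCCCCCCCCCC[Mg]Br | intermediate
7 | 3-ethoxy-1-henicosyl-4-methoxy-2-methylcyclobut-2-en-1-ol (mixture of diastereomers, formed as its magnesium alkoxide) | CCCCCCCCCCCCCCCCCCCCCC1(O)C(C)=C(OCC)C1OC | intermediate
8 | 3-henicosyl-4-methoxy-2-methylcyclobut-2-en-1-one (racemic) | CCCCCCCCCCCCCCCCCCCCCC1=C(C)C(=O)C1OC | intermediate
9 | ethoxyethyne | C#COCC | starting material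
10 | (3E)-3-henicosyl-4-methoxy-2-methylbuta-1,3-dien-1-one (vinylketene) | O=C=C(C)/C(CCCCCCCCCCCCCCCCCCCCC)=C/OC | intermediate
11 | 3-ethoxy-4-[(E)-1-methoxytricos-1-en-2-yl]-4-methylcyclobut-2-en-1-one (racemic) | CCOC1=CC(=O)C1(C)/C(CCCCCCCCCCCCCCCCCCCCC)=C/OC | intermediate
12 | (3E,5E)-3-ethoxy-5-henicosyl-6-methoxy-4-methylhexa-1,3,5-trien-1-one (dienylketene) | O=C=C/C(OCC)=C(C)\C(CCCCCCCCCCCCCCCCCCCCC)=C\OC | intermediate
13 | 3-ethoxy-5-henicosyl-6-methoxy-4-methylcyclohexa-2,4-dien-1-one (racemic) | CCOC1=CC(=O)C(OC)C(CCCCCCCCCCCCCCCCCCCCC)=C1C | intermediate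
14 | 5-ethoxy-3-henicosyl-2-methoxy-4-methylphenol | CCOc1cc(O)c(OC)c(CCCCCCCCCCCCCCCCCCCCC)c1C | intermediate
15 | 1-ethoxy-3-henicosyl-4,5-dimethoxy-2-methylbenzene | CCOc1cc(OC)c(OC)c(CCCCCCCCCCCCCCCCCCCCC)c1C | intermediate
16 | 2-henicosyl-6-methoxy-3-methylcyclohexa-2,5-diene-1,4-dione (achiral) | CCCCCCCCCCCCCCCCCCCCCC1=C(C)C(=O)C=C(OC)C1=O | target

**Step count**

Total step count: 5. Longest linear sequence: 5 steps (1 + 2 → 4 → 8 → 14 → 15 → 16).

**Steps most likely to fail**

Step 3. The vinylketene may be lost to self-dimerization or to acylation of the product phenol, and the ynol ether may undergo thermal retro-ene decomposition before it is captured. The fallback gives up the annulation and attaches the chain to a ready-made quinone by radical C–H alkylation. It sets out from 5 and comes back at 16. Grignard reagent 6 (from 5 as in step 2) is carboxylated (CO2, THF; then HCl) to docosanoic acid F1, which is also a catalogue compound. Commercial 2-methoxy-5-methylphenol is oxidised with (KSO3)2NO (aqueous acetone, KH2PO4) to 2-methoxy-5-methylcyclohexa-2,5-diene-1,4-dione F2. AgNO3 (catalytic) and (NH4)2S2O8 in MeCN/H2O at 65 °C should then decarboxylate F1 to the henicosyl radical. This should add to the ring CH beside the methyl-bearing carbon of F2, because the other CH is the deactivated α-carbon of the vinylogous ester, and reoxidation gives 16.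

Step 2. The cyclobutenolate may undergo anion-accelerated electrocyclic ring opening before it is protonated, or the four-membered ring may decompose under acid during the transposition. The fallback avoids any organometallic addition to a four-membered ring and brings in the last oxygen by a final phenol oxidation. It sets out from 5 and comes back at 16. Alkylation of LiC≡CH·H2NCH2CH2NH2 with 5 (DMSO/THF) should give tricos-1-yne F3. Keteniminium [2+2] cycloaddition (N,N-dimethylpropanamide, (CF3SO2)2O, 2,4,6-collidine, ClCH2CH2Cl, reflux) should give N-(3-henicosyl-4-methylcyclobut-2-en-1-ylidene)-N-methylmethanaminium trifluoromethanesulfonate F4, which aqueous work-up hydrolyses to 3-henicosyl-4-methylcyclobut-2-en-1-one F5. Thermal benzannulation of F5 with methoxyethyne F6 (from chloroacetaldehyde dimethyl acetal and NaNH2 in liquid NH3) in PhMe at 80 °C should give 3-henicosyl-5-methoxy-2-methylphenol F7. Here the ketene carbon becomes C4 and the ynol ether supplies C5 and C6. Oxidation with (KSO3)2NO at the free para position then gives 16.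

Step 1. Oligomerization of the alkoxyketene, and acylation or hydrochlorination of the ynol ether, may outrun the [2+2] cycloaddition. The fallback builds 4 from a ready-made four-membered ring. It sets out from none of the numbered compounds, since 1 and 2 are both replaced by commercial diethyl squarate (3,4-diethoxycyclobut-3-ene-1,2-dione), and comes back at 4. MeLi (THF, −78 °C) should add once to give 2,3-diethoxy-4-hydroxy-4-methylcyclobut-2-en-1-one F8. Aqueous HCl rearranges it to 3-ethoxy-4-methylcyclobut-3-ene-1,2-dione F9. LiAlH(OtBu)3 (THF, −78 °C) should reduce the more electrophilic carbonyl, the one next to the ethoxy-bearing carbon and not the vinylogous ester carbonyl, to give 3-ethoxy-4-hydroxy-2-methylcyclobut-2-en-1-one F10. MeI/Ag2O then gives 4.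

**Further compounds**

F1 | step 3 | docosanoic acid | CCCCCCCCCCCCCCCCCCCCCC(=O)O
F2 | step 3 | 2-methoxy-5-methylcyclohexa-2,5-diene-1,4-dione | COC1=CC(=O)C(C)=CC1=O
F3 | step 2 | tricos-1-yne | C#CCCCCCCCCCCCCCCCCCCCCC
F4 | step 2 | N-(3-henicosyl-4-methylcyclobut-2-en-1-ylidene)-N-methylmethanaminium trifluoromethanesulfonate (racemic) | CCCCCCCCCCCCCCCCCCCCCC1=CC(=[N+](C)C)C1C.[O-]S(=O)(=O)C(F)(F)F
F5 | step 2 | 3-henicosyl-4-methylcyclobut-2-en-1-one (racemic) | CCCCCCCCCCCCCCCCCCCCCC1=CC(=O)C1C
F6 | step 2 | methoxyethyne | C#COC
F7 | step 2 | 3-henicosyl-5-methoxy-2-methylphenol | COc1cc(O)c(C)c(CCCCCCCCCCCCCCCCCCCCC)c1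
F8 | step 1 | 2,3-diethoxy-4-hydroxy-4-methylcyclobut-2-en-1-one (racemic) | CCOC1=C(OCC)C(C)(O)C1=O
F9 | step 1 | 3-ethoxy-4-methylcyclobut-3-ene-1,2-dione | CCOC1=C(C)C(=O)C1=O
F10 | step 1 | 3-ethoxy-4-hydroxy-2-methylcyclobut-2-en-1-one (racemic) | CCOC1=C(C)C(=O)C1O
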